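**Retrosynthetic overview**

1. Ring C is opened at O1–C2 and C2–C3. This gives a 2-hydroxy-ω-methoxyacetophenone that carries all of ring A, and a benzyl-protected 3,5-dihydroxy-4-methoxybenzoyl chloride (ring B). The two are joined by Baker–Venkataraman aroyl transfer and cyclodehydration.
2. The methoxyacetyl group goes onto the only free carbon of ring A (the future C4a) by directed ortho-metalation of the ring A phenol.
3. The strategy rests on ring A: C6, C7, C8 and C8a are four adjacent oxygen-bearing carbons with C6 and C8a para, which is the pattern of the four carbons of a squarate ester. C5 with its oxygen, and C4a, are the two carbons of a 1-alkoxyvinyl group. Ring A is therefore made by thermal ring expansion of a 4-(1-ethoxyvinyl)cyclobutenone.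
4. That cyclobutenone comes from mono-addition of 1-ethoxyvinyllithium to dimethyl squarate and capping of the carbinol as its methoxymethyl (MOM) ether.
5. Order of ring formation: ring A (step 3), then ring C (step 13); ring B is bought as an aromatic ester.

Key step: step 3

Remark: every chiral intermediate (the cyclobutenones, the oxan-2-yl acetals and the 2-methoxy-1,3-diketone) is racemic; the target is achiral, so this has no consequence.

**Route**

Step 1
Reactants: 1 dimethyl squarate (3,4-dimethoxycyclobut-3-ene-1,2-dione); 2 ethyl vinyl ether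
Product: 4 rac-4-(1-ethoxyvinyl)-4-hydroxy-2,3-dimethoxycyclobut-2-en-1-one, via 1-ethoxyvinyllithium 3 (not isolated)
Conditions: 2 (1.3 equiv), t-BuLi (1.1 equiv), THF, −78 to 0 °C; then added to 1, THF, −78 °C; H2O (pH 7 buffer) at −78 °C
Reagents that add atoms: none
Why: α-Lithiation of the vinyl ether gives 3, which should add once, in 1,2-fashion, to one of the two equivalent carbonyls of the symmetric squarate at −78 °C (organolithium 1,2-addition to a squarate ester); the new quaternary carbinol centre is formed racemic and is destroyed in step 3.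

Step 2
Reactants: 4 rac-4-(1-ethoxyvinyl)-4-hydroxy-2,3-dimethoxycyclobut-2-en-1-one
Product: 5 rac-4-(1-ethoxyvinyl)-2,3-dimethoxy-4-(methoxymethoxy)cyclobut-2-en-1-one
Conditions: MOMCl (3 equiv), i-Pr2NEt (4 equiv), CH2Cl2, 0 °C to rt
Reagents that add atoms: chloromethyl methyl ether, COCCl
Why: O-Alkylation of the fairly acidic tertiary carbinol with the reactive α-chloro ether under amine base (methoxymethyl ether formation) leaves the acid-sensitive enol ether untouched and marks the future C6 oxygen.

Step 3
Reactants: 5 rac-4-(1-ethoxyvinyl)-2,3-dimethoxy-4-(methoxymethoxy)cyclobut-2-en-1-one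
Product: 8 5-ethoxy-2,3-dimethoxy-4-(methoxymethoxy)phenol, via dienylketene 6 (not isolated), via cyclohexa-2,4-dienone 7 (not isolated)
Conditions: toluene (degassed, 0.02 M, base-washed glassware), 110 °C, argon
Reagents that add atoms: none
Why: Heating breaks the C1–C4 bond of the cyclobutenone in a thermal conrotatory four-electron ring opening to give dienylketene 6. The ketene carbon and the terminal CH2 of the ethoxyvinyl group then join in a thermal disrotatory six-electron electrocyclisation; this closes ring A, forms the future C8a–C4a bond and gives dienone 7, which enolises to phenol 8. The closest known reaction type is the thermal ring expansion of 4-alkenyl-4-hydroxy or 4-alkoxy cyclobutenones from squarate esters to hydroquinone derivatives (Moore-type rearrangement). No stereocentre is formed, and the quaternary centre of 5 disappears. The step needs torquoselectivity: the oxygen donor on C4 prefers to rotate outward, which turns the ethoxyvinyl group inward, cis to the ketene, and any ketene of the other geometry can only revert to 5. Regiochemistry is fixed because the ketene carbon can bond only to the single vinyl terminus, so the free hydroxyl (future C8a–O) ends para to the MOM-capped oxygen (future C6–O), with the ethoxy group (future C5–O) and the one ring hydrogen (future C4a) between them.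

Step 4
Reactants: 8 5-ethoxy-2,3-dimethoxy-4-(methoxymethoxy)phenol
Product: 9 rac-2-[5-ethoxy-2,3-dimethoxy-4-(methoxymethoxy)phenoxy]oxane
Conditions: 3,4-dihydro-2H-pyran (3 equiv), PPTS (cat.), CH2Cl2, rt
Reagents that add atoms: 3,4-dihydro-2H-pyran, C1=COCCC1
Why: Acid-catalysed addition of the phenol to the enol ether (tetrahydropyranyl acetal formation) installs a lithium-directing group that can later be removed without loss of the aryl MOM ether; the acetal carbon is a racemic stereocentre of no consequence.

Step 5
Reactants: 10 methoxyacetyl chloride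
Product: 11 N,2-dimethoxy-N-methylacetamide
Conditions: MeNHOMe·HCl (1.1 equiv), Et3N (2.2 equiv), CH2Cl2, 0 °C to rt
Reagents that add atoms: N,O-dimethylhydroxylamine hydrochloride, CNOC.Cl
Why: N-Acylation of the hydroxylamine by the acid chloride (Weinreb amide formation) gives an acyl donor that reacts only once with an organolithium.

Step 6
Reactants: 9 rac-2-[5-ethoxy-2,3-dimethoxy-4-(methoxymethoxy)phenoxy]oxane; 11 N,2-dimethoxy-N-methylacetamide
Product: 13 rac-1-[2-ethoxy-4,5-dimethoxy-3-(methoxymethoxy)-6-(oxan-2-yloxy)phenyl]-2-methoxyethan-1-one, via aryllithium 12 (not isolated)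
Conditions: n-BuLi (1.2 equiv), TMEDA, THF, −20 to 0 °C; then 11, −78 °C to rt; H2O
Reagents that add atoms: none
Why: Directed ortho-metalation: the single ring hydrogen lies between the acetal oxygen and the ethoxy group, which both coordinate lithium, so deprotonation can occur only there, and the chelating amide stops the acylation at the ketone (Weinreb ketone synthesis).

Step 7
Reactants: 13 rac-1-[2-ethoxy-4,5-dimethoxy-3-(methoxymethoxy)-6-(oxan-2-yloxy)phenyl]-2-methoxyethan-1-one
Product: 14 1-[2-ethoxy-6-hydroxy-4,5-dimethoxy-3-(methoxymethoxy)phenyl]-2-methoxyethan-1-one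
Conditions: PPTS (cat.), MeOH, 40 °C
Reagents that add atoms: none
Why: Mild acid-catalysed transacetalisation with methanol should cleave the aryl tetrahydropyranyl acetal, which is far more labile than the aryl MOM ether, and the freed phenol is held by a hydrogen bond to the ketone.

Step 8
Reactants: 15 methyl 3,5-dihydroxy-4-methoxybenzoate
Product: 16 methyl 3,5-bis(benzyloxy)-4-methoxybenzoate
Conditions: BnBr (2.4 equiv), K2CO3 (3 equiv), DMF, 60 °C
Reagents that add atoms: benzyl bromide, BrCc1ccccc1
Why: Williamson etherification of both phenols gives a ring B unit that is stable to the basic acyl-transfer chemistry and is cleaved by BCl3 at the end.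

Step 9
Reactants: 16 methyl 3,5-bis(benzyloxy)-4-methoxybenzoate
Product: 17 3,5-bis(benzyloxy)-4-methoxybenzoic acid
Conditions: LiOH·H2O, THF/MeOH/H2O, 50 °C; then 1 M HCl
Reagents that add atoms: lithium hydroxide, [Li+].[OH-]
Why: Ester saponification by acyl substitution with hydroxide; benzyl and methyl ethers are inert.

Step 10
Reactants: 17 3,5-bis(benzyloxy)-4-methoxybenzoic acid
Product: 18 3,5-bis(benzyloxy)-4-methoxybenzoyl chloride
Conditions: (COCl)2 (1.5 equiv), DMF (cat.), CH2Cl2, 0 °C to rt
Reagents that add atoms: oxalyl chloride, ClC(=O)C(Cl)=O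
Why: Acid chloride formation under DMF catalysis takes place below room temperature and gives only gaseous co-products, so 18 can be used crude.

Step 11
Reactants: 14 1-[2-ethoxy-6-hydroxy-4,5-dimethoxy-3-(methoxymethoxy)phenyl]-2-methoxyethan-1-one; 18 3,5-bis(benzyloxy)-4-methoxybenzoyl chloride
Product: 19 3-ethoxy-5,6-dimethoxy-2-(methoxyacetyl)-4-(methoxymethoxy)phenyl 3,5-bis(benzyloxy)-4-methoxybenzoate
Conditions: Et3N (2 equiv), DMAP (cat.), CH2Cl2, 0 °C to rt
Reagents that add atoms: none
Why: DMAP-catalysed O-aroylation of the only free hydroxyl (nucleophilic acyl substitution) places the ring B acyl group next to the ketone for the transfer that follows.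

Step 12
Reactants: 19 3-ethoxy-5,6-dimethoxy-2-(methoxyacetyl)-4-(methoxymethoxy)phenyl 3,5-bis(benzyloxy)-4-methoxybenzoate
Product: 20 rac-1-[3,5-bis(benzyloxy)-4-methoxyphenyl]-3-[2-ethoxy-6-hydroxy-4,5-dimethoxy-3-(methoxymethoxy)phenyl]-2-methoxypropane-1,3-dione
Conditions: LiN(SiMe3)2 (3 equiv), THF, −78 to 0 °C; then AcOH
Reagents that add atoms: none
Why: Baker–Venkataraman rearrangement: the ketone enolate attacks the neighbouring aryl ester through a six-membered transition state and moves the aroyl group from oxygen to carbon, forming the C2–C3 bond of the future ring C; the product, expected as a mixture of keto, enol and ring-closed tautomers, is used crude.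

Step 13
Reactants: 20 rac-1-[3,5-bis(benzyloxy)-4-methoxyphenyl]-3-[2-ethoxy-6-hydroxy-4,5-dimethoxy-3-(methoxymethoxy)phenyl]-2-methoxypropane-1,3-dione
Product: 21 2-[3,5-bis(benzyloxy)-4-methoxyphenyl]-5-ethoxy-6-hydroxy-3,7,8-trimethoxy-4H-chromen-4-one
Conditions: HCl (3 M in MeOH), 60 °C
Reagents that add atoms: none
Why: Acid-catalysed cyclodehydration closes ring C (attack of the phenol oxygen on the aroyl carbonyl, then loss of water), and the same acid in methanol removes the MOM acetal by exchange, while benzyl, methyl and ethyl ethers should survive.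

Step 14
Reactants: 21 2-[3,5-bis(benzyloxy)-4-methoxyphenyl]-5-ethoxy-6-hydroxy-3,7,8-trimethoxy-4H-chromen-4-one
Product: 22 5,6,3',5'-tetrahydroxy-3,7,8,4'-tetramethoxyflavone, i.e. 2-(3,5-dihydroxy-4-methoxyphenyl)-5,6-dihydroxy-3,7,8-trimethoxy-4H-chromen-4-one
Conditions: BCl3 (1 M in CH2Cl2, 8 equiv), pentamethylbenzene (6 equiv), CH2Cl2, −78 to 0 °C; then H2O
Reagents that add atoms: none
Why: Lewis-acid ether cleavage: BCl3 removes both benzyl groups, with pentamethylbenzene trapping the benzyl cations, and cleaves the 5-O-ethyl group through a six-membered boron chelate between the C4 carbonyl and the C5 oxygen (peri-assisted dealkylation), whereas the 3-, 7-, 8- and 4'-methoxy groups cannot form this chelate and should survive at 0 °C or below.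

**Compound list**

1 | dimethyl squarate (3,4-dimethoxycyclobut-3-ene-1,2-dione) | COC1=C(OC)C(=O)C1=O | starting material
2 | ethyl vinyl ether | C=COCC | starting material
3 | 1-ethoxyvinyllithium | [Li]C(=C)OCC | intermediate (not isolated)
4 | rac-4-(1-ethoxyvinyl)-4-hydroxy-2,3-dimethoxycyclobut-2-en-1-one | CCOC(=C)C1(O)C(=O)C(OC)=C1OC | intermediate
5 | rac-4-(1-ethoxyvinyl)-2,3-dimethoxy-4-(methoxymethoxy)cyclobut-2-en-1-one | CCOC(=C)C1(OCOC)C(=O)C(OC)=C1OC | intermediate
6 | (3Z)-5-ethoxy-2,3-dimethoxy-4-(methoxymethoxy)hexa-1,3,5-trien-1-one (dienylketene) | O=C=C(OC)/C(OC)=C(OCOC)\C(=C)OCC | intermediate (not isolated)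
7 | 5-ethoxy-2,3-dimethoxy-4-(methoxymethoxy)cyclohexa-2,4-dien-1-one | O=C1CC(OCC)=C(OCOC)C(OC)=C1OC | intermediate (not isolated)
8 | 5-ethoxy-2,3-dimethoxy-4-(methoxymethoxy)phenol | CCOc1cc(O)c(OC)c(OC)c1OCOC | intermediate
9 | rac-2-[5-ethoxy-2,3-dimethoxy-4-(methoxymethoxy)phenoxy]oxane | CCOc1cc(OC2CCCCO2)c(OC)c(OC)c1OCOC | intermediate
10 | methoxyacetyl chloride | COCC(Cl)=O | starting material
11 | N,2-dimethoxy-N-methylacetamide | COCC(=O)N(C)OC | intermediate
12 | rac-[2-ethoxy-4,5-dimethoxy-3-(methoxymethoxy)-6-(oxan-2-yloxy)phenyl]lithium | [Li]c1c(OCC)c(OCOC)c(OC)c(OC)c1OC1CCCCO1 | intermediate (not isolated)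
13 | rac-1-[2-ethoxy-4,5-dimethoxy-3-(methoxymethoxy)-6-(oxan-2-yloxy)phenyl]-2-methoxyethan-1-one | CCOc1c(OCOC)c(OC)c(OC)c(OC2CCCCO2)c1C(=O)COC | intermediate
14 | 1-[2-ethoxy-6-hydroxy-4,5-dimethoxy-3-(methoxymethoxy)phenyl]-2-methoxyethan-1-one | CCOc1c(OCOC)c(OC)c(OC)c(O)c1C(=O)COC | intermediate
15 | methyl 3,5-dihydroxy-4-methoxybenzoate | COC(=O)c1cc(O)c(OC)c(O)c1 | starting material
16 | methyl 3,5-bis(benzyloxy)-4-methoxybenzoate | COC(=O)c1cc(OCc2ccccc2)c(OC)c(OCc2ccccc2)c1 | intermediate
17 | 3,5-bis(benzyloxy)-4-methoxybenzoic acid | OC(=O)c1cc(OCc2ccccc2)c(OC)c(OCc2ccccc2)c1 | intermediate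
18 | 3,5-bis(benzyloxy)-4-methoxybenzoyl chloride | ClC(=O)c1cc(OCc2ccccc2)c(OC)c(OCc2ccccc2)c1 | intermediate
19 | 3-ethoxy-5,6-dimethoxy-2-(methoxyacetyl)-4-(methoxymethoxy)phenyl 3,5-bis(benzyloxy)-4-methoxybenzoate | CCOc1c(OCOC)c(OC)c(OC)c(OC(=O)c2cc(OCc3ccccc3)c(OC)c(OCc3ccccc3)c2)c1C(=O)COC | intermediate
20 | rac-1-[3,5-bis(benzyloxy)-4-methoxyphenyl]-3-[2-ethoxy-6-hydroxy-4,5-dimethoxy-3-(methoxymethoxy)phenyl]-2-methoxypropane-1,3-dione | CCOc1c(OCOC)c(OC)c(OC)c(O)c1C(=O)C(OC)C(=O)c1cc(OCc2ccccc2)c(OC)c(OCc2ccccc2)c1 | intermediate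
21 | 2-[3,5-bis(benzyloxy)-4-methoxyphenyl]-5-ethoxy-6-hydroxy-3,7,8-trimethoxy-4H-chromen-4-one | CCOc1c(O)c(OC)c(OC)c2oc(-c3cc(OCc4ccccc4)c(OC)c(OCc4ccccc4)c3)c(OC)c(=O)c12 | intermediate
22 | 5,6,3',5'-tetrahydroxy-3,7,8,4'-tetramethoxyflavone | COc1c(O)cc(-c2oc3c(OC)c(OC)c(O)c(O)c3c(=O)c2OC)cc1O | target

**Step count**

Total: 14 steps. Longest linear sequence: 10 steps (steps 1, 2, 3, 4, 6, 7, 11, 12, 13, 14).

**Steps most likely to fail**

Step 3. The ring expansion may suffer from air oxidation of the very electron-rich phenol as it forms, from hydrolysis of the enol ether by traces of acid before the ring opens, or from diversion of the ketene if the capped carbinol cyclises slowly. The fallback sets out from 4 and runs the expansion at the hydroquinone level, with the two oxygens told apart later by chelation. Heating 4 in degassed toluene under argon should give 5-ethoxy-2,3-dimethoxybenzene-1,4-diol F1, which is not purified but capped at once with excess MOMCl and i-Pr2NEt to give 1-ethoxy-3,4-dimethoxy-2,5-bis(methoxymethoxy)benzene F2. Lithiation of its single ring hydrogen with n-BuLi gives [2-ethoxy-4,5-dimethoxy-3,6-bis(methoxymethoxy)phenyl]lithium F3, and acylation with 11 gives 1-[2-ethoxy-4,5-dimethoxy-3,6-bis(methoxymethoxy)phenyl]-2-methoxyethan-1-one F4. HCl in MeOH removes both acetals to give 1-(2-ethoxy-3,6-dihydroxy-4,5-dimethoxyphenyl)-2-methoxyethan-1-one F5. One equivalent of MOMCl with i-Pr2NEt at 0 °C should then cap only the hydroxyl that is not hydrogen-bonded to the ketone, and the route is rejoined at 14.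

Step 6. The crowded aryllithium, flanked by two alkoxy groups, may take a proton from the α-methylene of amide 11 instead of adding to its carbonyl, or may add so slowly that it decays on warming. The fallback sets out from 9 and changes the bond-forming event from acyl substitution to carbonyl addition followed by oxidation. Aryllithium 12, made as before, is treated at −78 °C with freshly distilled methoxyacetaldehyde, a far more reactive electrophile, to give 1-[2-ethoxy-4,5-dimethoxy-3-(methoxymethoxy)-6-(oxan-2-yloxy)phenyl]-2-methoxyethan-1-ol F6 as a mixture of diastereomers. Oxidation with Dess–Martin periodinane buffered with NaHCO3 in CH2Cl2 then returns the route at 13.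

Step 14. The single Lewis-acid step may over-dealkylate (loss of the 3-O-methyl group, or of the crowded 4'-O-methyl group with help from a neighbouring borate), may stop before the 5-O-ethyl group is cleaved, or may C-benzylate the rings. The fallback sets out from 21 and separates the two deprotections by mechanism. Hydrogenolysis with H2 over Pd/C (zerovalent palladium on carbon) in EtOAc/THF should remove only the benzyl groups and give 2-(3,5-dihydroxy-4-methoxyphenyl)-5-ethoxy-6-hydroxy-3,7,8-trimethoxy-4H-chromen-4-one F7. Anhydrous AlCl3 in MeCN at rt to 50 °C, a milder chelation-controlled 5-O-dealkylation, then cleaves the ethyl group and returns the route at 22.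

**Further compounds**

F1 | step 3 | 5-ethoxy-2,3-dimethoxybenzene-1,4-diol | CCOc1cc(O)c(OC)c(OC)c1O
F2 | step 3 | 1-ethoxy-3,4-dimethoxy-2,5-bis(methoxymethoxy)benzene | CCOc1cc(OCOC)c(OC)c(OC)c1OCOC
F3 | step 3 | [2-ethoxy-4,5-dimethoxy-3,6-bis(methoxymethoxy)phenyl]lithium | [Li]c1c(OCC)c(OCOC)c(OC)c(OC)c1OCOC
F4 | step 3 | 1-[2-ethoxy-4,5-dimethoxy-3,6-bis(methoxymethoxy)phenyl]-2-methoxyethan-1-one | CCOc1c(OCOC)c(OC)c(OC)c(OCOC)c1C(=O)COC
F5 | step 3 | 1-(2-ethoxy-3,6-dihydroxy-4,5-dimethoxyphenyl)-2-methoxyethan-1-one | CCOc1c(O)c(OC)c(OC)c(O)c1C(=O)COC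
F6 | step 6 | 1-[2-ethoxy-4,5-dimethoxy-3-(methoxymethoxy)-6-(oxan-2-yloxy)phenyl]-2-methoxyethan-1-ol (mixture of diastereomers) | CCOc1c(OCOC)c(OC)c(OC)c(OC2CCCCO2)c1C(O)COC
F7 | step 14 | 2-(3,5-dihydroxy-4-methoxyphenyl)-5-ethoxy-6-hydroxy-3,7,8-trimethoxy-4H-chromen-4-one | CCOc1c(O)c(OC)c(OC)c2oc(-c3cc(O)c(OC)c(O)c3)c(OC)c(=O)c12
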